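Start from the slowness of the flask and ask whether it moves with the charge, since where every step is of first order a fraction of the charge at a given time doesn't depend on the charge, and the flasks asked about span a factor of 25.0 in charge.

| flask | starting material | remark | time |
|---|---|---|---|
| Sunday's | 0.099 M | run made earlier |  |
| Tuesday's | 0.56 M | run made earlier |  |
| spring | 0.12 M |  | 40 min |
| noon | 0.30 M |  | 40 min |
| midnight | 1.0 M |  | 40 min |
| summer | 3.0 M |  | 40 min |

| run | time / min | target / % | isomer of the product A / % |
|---|---|---|---|
| Sunday's | 6.00 | 30.5 | 50.5 |
| Sunday's | 12.0 | 19.1 | 64.5 |
| Sunday's | 15.0 | 16.5 | 69.0 |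
| Sunday's | 25.0 | 12.7 | 74.9 |
| Sunday's | 30.0 | 11.5 | 76.4 |
| Tuesday's | 2.50 | 42.7 | 34.3 |
| Tuesday's | 4.00 | 37.1 | 41.9 |
| Tuesday's | 8.00 | 25.2 | 56.9 |
| Tuesday's | 15.0 | 16.0 | 69.0 |
| Tuesday's | 30.0 | 11.6 | 76.3 |

(standard deviation of a reading: 0.3 percentage points)

- "hardly changes" means that all values lie within two and a half points (for a concentration: within two and a half percent of the largest)

1. share of target in all that became target or isomer of the product A or third isomer or isomer of the product B for spring, noon, midnight, summer, in this order
2. how that number moves from the first to the last of them (hardly changes / rises, then falls / falls all the way / falls, then rises / rises all the way)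

Go to logarithms first: at 15.0 min Sunday's and Tuesday's flasks hold 16.5% and 16.0% of the charge as target, and across 0.753 decades of charge this gives 0.0178; call this size the charge slope, the change in the base-ten logarithm of the target's fraction per decade of charge. At 30.0 min the same reckoning gives a size of 0.00500 with the opposite sign, so take the larger size as the cautious reading, since each reading scatters by 0.3 percentage points.

Then ask whether the share's denominator moves as well: at 30.0 min the fraction outside target and isomer of the product A is 12.1% in Sunday's flask and 12.1% in Tuesday's, so read no charge effect there either.

Finally ask how far the slope carries from spring to summer, though summer's charge is higher than Tuesday's: the flasks lie 1.40 decades apart, and multiplying by 2.3 turns a small base-ten logarithm into a relative change, so the slope allows a fraction near 11.6% an estimated shift of 0.66 points, set against the 2.50 points of the band. My reckoning therefore commits to the shape, hardly changes, and leaves the level open.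

The forecast gives 10.7%, 10.7%, 10.7% and 10.7%, hardly changes, on the ground that the change in charge “alters nothing beyond scatter”.

The flasks give 11.4%, 11.4%, 11.4% and 11.4%, hardly changes.

    starting material ⇌ target (K = 2.70, k = 1.30 min⁻¹)
    starting material ⇌ isomer of the product A (K = 21.0, k = 0.500 min⁻¹)
    starting material ⇌ third isomer (K = 0.320, k = 0.480 min⁻¹)
    starting material ⇌ dormant form (K = 0.670, k = 0.00270 min⁻¹)
    starting material → decomposition product (k = 1.90 × 10⁻⁵ min⁻¹)
    target ⇌ isomer of the product B (K = 0.410, k = 0.0350 min⁻¹)

In spring, 3.9% of the charge still stands as starting material at 40.0 min, outside the share's sum. Put the charge slope to noon and midnight, 0.523 decades apart: it allows an estimated shift of 0.25 points, and the two flasks stand at 11.4% and 11.4%.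

(The earlier runs and the new flask are simulated from invented constants, noise included.)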